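**Plan**
- Retrosynthetic cuts, in order: the fourteen O-benzyl bonds and the C8–Br bond of the lower unit; the gallate ester C–O bond at O3; the interflavan C4–C6 bond; the O1–C8a aryl ether bond of ring C of the upper unit; the oxirane C–O bonds; the C3–C4 π bond (back to an alkyne); the C2–C3 bond.
- Forward: ring A (from 1,3,5-trifluorobenzene) and ring B are joined through a three-carbon alkyne chain. Ring C is then closed by SNAr of the C2 alkoxide on C8a–F, with a cis-3,4-oxirane in place as a temporary ring. C6 of C8-bromo-blocked gallocatechin (rings D, F, E) opens the oxirane at C4, O3 is galloylated, and all benzyl groups and the bromine are removed together.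
- Enabling feature: C8a of ring A is meta to both C5–O and C7–O, so the anionic intermediate carries its charge on C4a, C6 and C8, none of which bears oxygen. Fluoride can therefore be displaced from this otherwise electron-rich ring.
- Because the C2–O bond is never broken, the threo C2/C3 relationship of the open chain becomes the 2,3-cis (epi) relationship of the flavan.
- Stereochemistry: C2 by catalyst control (BINOL–titanium alkynylzinc addition); C3 and C4 of the oxirane from C2 by hydroxyl-directed epoxidation of the Z-allylic alcohol; C4 of the target by anti opening of the oxirane (3,4-trans, 4β); C2 and C3 of the lower unit from (+)-gallocatechin.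

Key step: step 7

Remark (assumptions): (+)-gallocatechin (2R,3S) is taken as a purchasable starting material. For step 4 the usual sense of induction of the (S)-BINOL/Ti(OiPr)4 alkynylzinc addition (attack on the Si face of an aryl aldehyde) is assumed; with the opposite sense (R)-BINOL would be used.

Step 1
Reactants: 1 1,3,5-trifluorobenzene
Product: 2 1,3-bis(benzyloxy)-5-fluorobenzene
Conditions: BnOH (2.1 equiv), NaH (2.2 equiv), NMP, 0 → 100 °C
Reagents that add atoms: benzyl alcohol, OCc1ccccc1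
Why: Twofold SNAr of sodium benzyloxide on the trifluoroarene, each fluoride being activated by the two meta fluorines; the last fluoride, now meta only to two alkoxy groups, reacts more slowly and should survive with 2.1 equivalents of alkoxide.

Step 2
Reactants: 2 1,3-bis(benzyloxy)-5-fluorobenzene
Product: 4 2,4-bis(benzyloxy)-6-fluorobenzaldehyde, via aryllithium 3 (not isolated)
Conditions: n-BuLi, THF, −78 °C; DMF, −78 → 0 °C; 1 M HCl
Reagents that add atoms: N,N-dimethylformamide, CN(C)C=O
Why: Directed ortho-lithiation at the C–H flanked by F and OBn (cooperative acidification; −78 °C keeps the ortho-fluoroaryllithium from losing LiF), followed by formylation of the aryllithium with DMF.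

Step 3
Reactants: 4 2,4-bis(benzyloxy)-6-fluorobenzaldehyde
Product: 5 1,5-bis(benzyloxy)-2-ethynyl-3-fluorobenzene
Conditions: dimethyl (1-diazo-2-oxopropyl)phosphonate, K2CO3, MeOH–THF, 0 °C → rt
Reagents that add atoms: dimethyl (1-diazo-2-oxopropyl)phosphonate, COP(=O)(OC)C(=[N+]=[N-])C(C)=O
Why: Seyferth–Gilbert homologation with the Ohira–Bestmann reagent: methanolysis gives the diazomethylphosphonate anion, which adds to the aldehyde, eliminates dimethyl phosphate and loses N2 with 1,2-hydride shift to the terminal alkyne, under a base too weak to displace the ring fluoride.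

Step 4
Reactants: 5 1,5-bis(benzyloxy)-2-ethynyl-3-fluorobenzene; 6 3,4,5-tris(benzyloxy)benzaldehyde
Product: 8 (1R)-3-[2,4-bis(benzyloxy)-6-fluorophenyl]-1-[3,4,5-tris(benzyloxy)phenyl]prop-2-yn-1-ol, via ethylzinc acetylide 7 (not isolated)
Conditions: 5, Et2Zn, toluene, reflux; then (S)-BINOL (20 mol %), Ti(OiPr)4 (50 mol %), CH2Cl2, rt; then 6, rt; aq NH4Cl
Reagents that add atoms: none
Why: Catalytic asymmetric alkynylation of an aryl aldehyde (alkynylzinc addition under BINOL–titanium control): the chiral titanium complex directs the acetylide to the Si face of 6 and so sets C2 (R in 8), the only stereocentre of the upper unit that is introduced by a reagent.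

Step 5
Reactants: 8 (1R)-3-[2,4-bis(benzyloxy)-6-fluorophenyl]-1-[3,4,5-tris(benzyloxy)phenyl]prop-2-yn-1-ol
Product: 9 (1S,2Z)-3-[2,4-bis(benzyloxy)-6-fluorophenyl]-1-[3,4,5-tris(benzyloxy)phenyl]prop-2-en-1-ol
Conditions: H2 (1 atm), Pd/CaCO3 poisoned with Pb(OAc)2, quinoline, EtOAc, rt, stopped after one equivalent of H2
Reagents that add atoms: none
Why: Lindlar semi-hydrogenation: syn addition of one equivalent of H2 on the poisoned palladium surface gives the Z-alkene, with quinoline suppressing over-reduction and hydrogenolysis of the benzyl ethers and the carbinol (the descriptor changes from R to S only through the priority change, the centre is untouched).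

Step 6
Reactants: 9 (1S,2Z)-3-[2,4-bis(benzyloxy)-6-fluorophenyl]-1-[3,4,5-tris(benzyloxy)phenyl]prop-2-en-1-ol
Product: 10 (R)-{(2S,3R)-3-[2,4-bis(benzyloxy)-6-fluorophenyl]oxiran-2-yl}[3,4,5-tris(benzyloxy)phenyl]methanol (cis-oxirane, threo to the carbinol)
Conditions: mCPBA (1.1 equiv), CH2Cl2–aq NaHCO3 (two-phase), 0 °C; crude product taken on at once
Reagents that add atoms: 3-chloroperoxybenzoic acid, O=C(OO)c1cccc(Cl)c1
Why: Hydroxyl-directed (Henbest-type) peracid epoxidation of a Z-allylic alcohol: allylic 1,3-strain against the cis aryl group holds the carbinol C–H in the alkene plane, so the hydrogen-bonded peracid is delivered to the face carrying OH, which is also the face not shielded by ring B, and the new stereocentres C3 and C4 arise threo to C2 as the cis-oxirane.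

Step 7
Reactants: 10 (R)-{(2S,3R)-3-[2,4-bis(benzyloxy)-6-fluorophenyl]oxiran-2-yl}[3,4,5-tris(benzyloxy)phenyl]methanol
Product: 12 (1aR,2R,7bR)-5,7-bis(benzyloxy)-2-[3,4,5-tris(benzyloxy)phenyl]-1a,7b-dihydro-2H-oxireno[2,3-c]chromene, via potassium alkoxide 11 (not isolated)
Conditions: KH (1.2 equiv), THF–DMF (3:1), 0.01 M, 0 °C → rt; aq NaHCO3 work-up, no silica
Reagents that add atoms: none
Why: KH gives the C2 potassium alkoxide, which adds to C8a of ring A to form a cyclohexadienyl (Meisenheimer-type) anion and then expels fluoride (addition–elimination SNAr). The closest known reaction type is the intramolecular SNAr etherification of 3,5-dialkoxyfluoroarenes by a benzylic alkoxide, used to close the pyran ring of flavan-3-ols. Ring C closes in the 6-exo-trig mode at C8a; this is feasible because C8a is meta to C5–O and C7–O, so the charge of the intermediate sits on C4a, C6 and C8, and because the cis-oxirane holds C2 and ring A on the same side of the C3–C4 bond. No new stereocentre is formed: C2 is carried over with retention since its C–O bond is not broken, so the threo epoxy alcohol becomes the 2,3-cis flavan with the oxirane on the face of the 2-aryl group, an epoxide that oxidation of a flav-3-ene would not give. The selectivity needed is attack of the alkoxide at C8a and not at the oxirane: the only close competitor, Payne rearrangement by attack at C3, is reversible and leads to a C4 alkoxide that cannot reach a C–F carbon, so it should drain back to 11. O3 is tied up in the oxirane and cannot close a five-membered ring, and high dilution holds back intermolecular opening.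

Step 8
Reactants: 13 (+)-gallocatechin, (2R,3S)-2-(3,4,5-trihydroxyphenyl)chromane-3,5,7-triol
Product: 14 (2R,3S)-5,7-bis(benzyloxy)-2-[3,4,5-tris(benzyloxy)phenyl]chroman-3-ol
Conditions: BnBr (5.5 equiv), K2CO3, DMF, Ar, 0 °C → rt
Reagents that add atoms: benzyl bromide, BrCc1ccccc1
Why: Williamson etherification of the five phenols, which alone are deprotonated by K2CO3 while the C3 alcohol is not, under argon to keep the pyrogallol ring from autoxidation; the stereocentres are untouched.

Step 9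
Reactants: 14 (2R,3S)-5,7-bis(benzyloxy)-2-[3,4,5-tris(benzyloxy)phenyl]chroman-3-ol
Product: 15 (2R,3S)-3,5,7-tris(benzyloxy)-2-[3,4,5-tris(benzyloxy)phenyl]chromane
Conditions: NaH, BnBr, n-Bu4NI (cat.), DMF, 0 °C → rt
Reagents that add atoms: benzyl bromide, BrCc1ccccc1
Why: Williamson etherification of the remaining secondary alcohol through its sodium alkoxide, so that the lower unit offers no free hydroxyl to the acylation of step 12.

Step 10
Reactants: 15 (2R,3S)-3,5,7-tris(benzyloxy)-2-[3,4,5-tris(benzyloxy)phenyl]chromane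
Product: 16 (2R,3S)-3,5,7-tris(benzyloxy)-8-bromo-2-[3,4,5-tris(benzyloxy)phenyl]chromane
Conditions: NBS (1.0 equiv), CH2Cl2, −78 → 0 °C
Reagents that add atoms: N-bromosuccinimide, O=C1CCC(=O)N1Br
Why: Electrophilic aromatic bromination goes to C8, the more reactive and less hindered of the two free positions of the 5,7-dialkoxy ring, and blocks it so that only C6 can later act as the nucleophile; the bromine leaves in step 13.

Step 11
Reactants: 12 (1aR,2R,7bR)-5,7-bis(benzyloxy)-2-[3,4,5-tris(benzyloxy)phenyl]-1a,7b-dihydro-2H-oxireno[2,3-c]chromene; 16 (2R,3S)-3,5,7-tris(benzyloxy)-8-bromo-2-[3,4,5-tris(benzyloxy)phenyl]chromane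
Product: 17 5,7,3',4',5'-penta-O-benzyl-epigallocatechin-(4β→6)-8-bromo-3,5,7,3',4',5'-hexa-O-benzyl-gallocatechin (upper unit 2R,3R, 2,3-cis, 3,4-trans, free 3-OH; lower unit 2R,3S)
Conditions: 12 added slowly to 16 (3 equiv) and BF3·OEt2 (0.3 equiv), CH2Cl2, −78 → −40 °C; excess 16 recovered
Reagents that add atoms: none
Why: Friedel–Crafts alkylation through Lewis-acid opening of the benzylic oxirane: BF3 ionises the C4–O bond to a cation stabilised by O1, C5–O and C7–O, and the only free nucleophilic carbon of 16 (C6, since C8 carries bromine) adds to the face opposite the C3 oxygen and the 2-aryl group, which sets C4 (3,4-trans, 4β) and frees the C3 hydroxyl, while slow addition of 12 to excess 16 holds back self-condensation on ring A of 12.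

Step 12
Reactants: 17 the 3-hydroxy dimer of step 11; 18 3,4,5-tris(benzyloxy)benzoic acid
Product: 19 3-O-[3,4,5-tris(benzyloxy)benzoyl]-5,7,3',4',5'-penta-O-benzyl-epigallocatechin-(4β→6)-8-bromo-3,5,7,3',4',5'-hexa-O-benzyl-gallocatechin
Conditions: DCC, DMAP, CH2Cl2, rt
Reagents that add atoms: none
Why: Steglich esterification (carbodiimide activation with DMAP as acyl-transfer catalyst) of the only free hydroxyl, the axial C3–OH of the upper unit, the lower C3–OH being a benzyl ether.

Step 13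
Reactants: 19 the fully protected 8-bromo gallate dimer of step 12
Product: 20 epigallocatechin 3-O-gallate-(4β→6)-gallocatechin (upper unit 2R,3R,4S; lower unit 2R,3S), the target
Conditions: H2 (1 atm), Pd(OH)2/C, NaOAc (1.1 equiv), THF–MeOH–H2O, rt
Reagents that add atoms: none
Why: Palladium-catalysed hydrogenolysis cleaves the fourteen O-benzyl groups and the aryl C–Br bond in one operation, NaOAc buffering the HBr so that the acid-labile interflavan bond and the gallate ester persist, and no stereocentre is touched.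

**Compound list**
1 | 1,3,5-trifluorobenzene | Fc1cc(F)cc(F)c1 | starting material
2 | 1,3-bis(benzyloxy)-5-fluorobenzene | Fc1cc(OCc2ccccc2)cc(OCc2ccccc2)c1 | intermediate
3 | [2,4-bis(benzyloxy)-6-fluorophenyl]lithium | [Li]c1c(F)cc(OCc2ccccc2)cc1OCc1ccccc1 | intermediate
4 | 2,4-bis(benzyloxy)-6-fluorobenzaldehyde | O=Cc1c(F)cc(OCc2ccccc2)cc1OCc1ccccc1 | intermediate
5 | 1,5-bis(benzyloxy)-2-ethynyl-3-fluorobenzene | C#Cc1c(F)cc(OCc2ccccc2)cc1OCc1ccccc1 | intermediate
6 | 3,4,5-tris(benzyloxy)benzaldehyde | O=Cc1cc(OCc2ccccc2)c(OCc2ccccc2)c(OCc2ccccc2)c1 | starting material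
7 | ethyl{[2,4-bis(benzyloxy)-6-fluorophenyl]ethynyl}zinc | CC[Zn]C#Cc1c(F)cc(OCc2ccccc2)cc1OCc1ccccc1 | intermediate
8 | (1R)-3-[2,4-bis(benzyloxy)-6-fluorophenyl]-1-[3,4,5-tris(benzyloxy)phenyl]prop-2-yn-1-ol | O[C@@H](C#Cc1c(F)cc(OCc2ccccc2)cc1OCc1ccccc1)c1cc(OCc2ccccc2)c(OCc2ccccc2)c(OCc2ccccc2)c1 | intermediate
9 | (1S,2Z)-3-[2,4-bis(benzyloxy)-6-fluorophenyl]-1-[3,4,5-tris(benzyloxy)phenyl]prop-2-en-1-ol | O[C@@H](/C=C\c1c(F)cc(OCc2ccccc2)cc1OCc1ccccc1)c1cc(OCc2ccccc2)c(OCc2ccccc2)c(OCc2ccccc2)c1 | intermediate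
10 | (R)-{(2S,3R)-3-[2,4-bis(benzyloxy)-6-fluorophenyl]oxiran-2-yl}[3,4,5-tris(benzyloxy)phenyl]methanol | O[C@H](c1cc(OCc2ccccc2)c(OCc2ccccc2)c(OCc2ccccc2)c1)[C@@H]1O[C@@H]1c1c(F)cc(OCc2ccccc2)cc1OCc1ccccc1 | intermediate
11 | potassium alkoxide of 10 | [K+].[O-][C@H](c1cc(OCc2ccccc2)c(OCc2ccccc2)c(OCc2ccccc2)c1)[C@@H]1O[C@@H]1c1c(F)cc(OCc2ccccc2)cc1OCc1ccccc1 | intermediate
12 | (1aR,2R,7bR)-5,7-bis(benzyloxy)-2-[3,4,5-tris(benzyloxy)phenyl]-1a,7b-dihydro-2H-oxireno[2,3-c]chromene (3,4-epoxyflavan, oxirane cis to the 2-aryl group) | O1[C@@H]2[C@H]1c1c(OCc3ccccc3)cc(OCc3ccccc3)cc1O[C@@H]2c1cc(OCc2ccccc2)c(OCc2ccccc2)c(OCc2ccccc2)c1 | intermediate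
13 | (+)-gallocatechin, (2R,3S)-2-(3,4,5-trihydroxyphenyl)chromane-3,5,7-triol | Oc1cc(O)c2C[C@H](O)[C@@H](c3cc(O)c(O)c(O)c3)Oc2c1 | starting material
14 | (2R,3S)-5,7-bis(benzyloxy)-2-[3,4,5-tris(benzyloxy)phenyl]chroman-3-ol | C(c1ccccc1)Oc1cc(OCc2ccccc2)c2C[C@H](O)[C@@H](c3cc(OCc4ccccc4)c(OCc4ccccc4)c(OCc4ccccc4)c3)Oc2c1 | intermediate
15 | (2R,3S)-3,5,7-tris(benzyloxy)-2-[3,4,5-tris(benzyloxy)phenyl]chromane | C(c1ccccc1)Oc1cc(OCc2ccccc2)c2C[C@H](OCc3ccccc3)[C@@H](c3cc(OCc4ccccc4)c(OCc4ccccc4)c(OCc4ccccc4)c3)Oc2c1 | intermediate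
16 | (2R,3S)-3,5,7-tris(benzyloxy)-8-bromo-2-[3,4,5-tris(benzyloxy)phenyl]chromane | C(c1ccccc1)Oc1cc(OCc2ccccc2)c2C[C@H](OCc3ccccc3)[C@@H](c3cc(OCc4ccccc4)c(OCc4ccccc4)c(OCc4ccccc4)c3)Oc2c1Br | intermediate
17 | 5,7,3',4',5'-penta-O-benzyl-epigallocatechin-(4β→6)-8-bromo-3,5,7,3',4',5'-hexa-O-benzyl-gallocatechin (upper 3-OH free) | O[C@@H]1[C@@H](c2c(OCc3ccccc3)c(Br)c3c(c2OCc2ccccc2)C[C@H](OCc2ccccc2)[C@@H](c2cc(OCc4ccccc4)c(OCc4ccccc4)c(OCc4ccccc4)c2)O3)c2c(OCc3ccccc3)cc(OCc3ccccc3)cc2O[C@@H]1c1cc(OCc2ccccc2)c(OCc2ccccc2)c(OCc2ccccc2)c1 | intermediate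
18 | 3,4,5-tris(benzyloxy)benzoic acid | OC(=O)c1cc(OCc2ccccc2)c(OCc2ccccc2)c(OCc2ccccc2)c1 | starting material
19 | 3-O-[3,4,5-tris(benzyloxy)benzoyl] ester of 17 | O=C(O[C@@H]1[C@@H](c2c(OCc3ccccc3)c(Br)c3c(c2OCc2ccccc2)C[C@H](OCc2ccccc2)[C@@H](c2cc(OCc4ccccc4)c(OCc4ccccc4)c(OCc4ccccc4)c2)O3)c2c(OCc3ccccc3)cc(OCc3ccccc3)cc2O[C@@H]1c1cc(OCc2ccccc2)c(OCc2ccccc2)c(OCc2ccccc2)c1)c1cc(OCc2ccccc2)c(OCc2ccccc2)c(OCc2ccccc2)c1 | intermediate
20 | epigallocatechin 3-O-gallate-(4β→6)-gallocatechin (upper unit 2R,3R,4S; lower unit 2R,3S) | O=C(O[C@@H]1[C@@H](c2c(O)cc3c(c2O)C[C@H](O)[C@@H](c2cc(O)c(O)c(O)c2)O3)c2c(O)cc(O)cc2O[C@@H]1c1cc(O)c(O)c(O)c1)c1cc(O)c(O)c(O)c1 | target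

**Totals**
Total step count: 13. Longest linear sequence: 10 steps (steps 1 to 7, then 11, 12 and 13).

**Steps most likely to fail**

Step 7. The alkoxide may be consumed by the oxirane (Payne shuttling followed by intermolecular opening) faster than it closes on the only weakly activated C8a–F carbon. The fallback exchanges the oxirane for a base-inert ring before closure. It sets out from 10, which with acetone and catalytic BF3·OEt2 at −30 °C should insert acetone at the benzylic carbon to give (R)-{(4S,5S)-5-[2,4-bis(benzyloxy)-6-fluorophenyl]-2,2-dimethyl-1,3-dioxolan-4-yl}[3,4,5-tris(benzyloxy)phenyl]methanol F1. The configuration at C4 is of no consequence here because C4 is ionised later. KH in DMF then closes ring C by the same SNAr to (2R,3S,4S)-5,7-bis(benzyloxy)-3,4-(isopropylidenedioxy)-2-[3,4,5-tris(benzyloxy)phenyl]chromane F2. TMSOTf at −78 °C in the presence of 16 opens the ketal, acetone is lost from C4, and C6 of 16 adds trans to O3; a desilylating work-up brings the route back at 17.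

Step 6. The very electron-rich aryl oxirane may be opened or rearranged by 3-chlorobenzoic acid as it forms, or face control may be eroded. The fallback puts ring closure before oxygenation and builds the oxirane on the ring. It sets out from 9, which with KH in THF–DMF should close by the same SNAr (the Z-alkene holding the chain cisoid) to (2S)-5,7-bis(benzyloxy)-2-[3,4,5-tris(benzyloxy)phenyl]-2H-chromene F3. NBS (1.0 equiv) in wet THF at −20 °C adds bromine to C3 from the face opposite the 2-aryl group and water to the benzylic C4 from the other face, giving (2R,3S,4R)-5,7-bis(benzyloxy)-3-bromo-2-[3,4,5-tris(benzyloxy)phenyl]chroman-4-ol F4. K2CO3 in MeOH closes the oxirane by backside displacement at C3, which places the oxygen on the face of the 2-aryl group, and the route is rejoined at 12.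

Step 11. The cation from the oxirane may be captured by the unblocked ring A of a second molecule of 12 (oligomerisation), or may undergo hydride shift to the 3-ketone (Meinwald-type), before the hindered C6 of 16 reaches it; later acylation of the hindered C3 hydroxyl may also be slow. The fallback uses a stable, already acylated C4 ether as the electrophile. It sets out from 12, which with 2-ethoxyethanol and PPTS should open trans to (2R,3R,4S)-5,7-bis(benzyloxy)-4-(2-ethoxyethoxy)-2-[3,4,5-tris(benzyloxy)phenyl]chroman-3-ol F5. Esterification with 18 (DCC, DMAP) gives (2R,3R,4S)-5,7-bis(benzyloxy)-4-(2-ethoxyethoxy)-2-[3,4,5-tris(benzyloxy)phenyl]chroman-3-yl 3,4,5-tris(benzyloxy)benzoate F6. TMSOTf-mediated condensation of F6 with 16 (equimolar, CH2Cl2, −78 °C, the 3-O-acyl group shielding one face of C4) comes back to the route at 19.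

Further compounds
F1 | step 7 | (R)-{(4S,5S)-5-[2,4-bis(benzyloxy)-6-fluorophenyl]-2,2-dimethyl-1,3-dioxolan-4-yl}[3,4,5-tris(benzyloxy)phenyl]methanol | O[C@H](c1cc(OCc2ccccc2)c(OCc2ccccc2)c(OCc2ccccc2)c1)[C@@H]1OC(C)(C)O[C@H]1c1c(F)cc(OCc2ccccc2)cc1OCc1ccccc1
F2 | step 7 | (2R,3S,4S)-5,7-bis(benzyloxy)-3,4-(isopropylidenedioxy)-2-[3,4,5-tris(benzyloxy)phenyl]chromane | CC1(C)O[C@@H]2[C@@H](O1)c1c(OCc3ccccc3)cc(OCc3ccccc3)cc1O[C@@H]2c1cc(OCc2ccccc2)c(OCc2ccccc2)c(OCc2ccccc2)c1
F3 | step 6 | (2S)-5,7-bis(benzyloxy)-2-[3,4,5-tris(benzyloxy)phenyl]-2H-chromene | O1c2cc(OCc3ccccc3)cc(OCc3ccccc3)c2C=C[C@H]1c1cc(OCc2ccccc2)c(OCc2ccccc2)c(OCc2ccccc2)c1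
F4 | step 6 | (2R,3S,4R)-5,7-bis(benzyloxy)-3-bromo-2-[3,4,5-tris(benzyloxy)phenyl]chroman-4-ol | O[C@H]1[C@H](Br)[C@@H](c2cc(OCc3ccccc3)c(OCc3ccccc3)c(OCc3ccccc3)c2)Oc2cc(OCc3ccccc3)cc(OCc3ccccc3)c12
F5 | step 11 | (2R,3R,4S)-5,7-bis(benzyloxy)-4-(2-ethoxyethoxy)-2-[3,4,5-tris(benzyloxy)phenyl]chroman-3-ol | O[C@@H]1[C@@H](OCCOCC)c2c(OCc3ccccc3)cc(OCc3ccccc3)cc2O[C@@H]1c1cc(OCc2ccccc2)c(OCc2ccccc2)c(OCc2ccccc2)c1
F6 | step 11 | (2R,3R,4S)-5,7-bis(benzyloxy)-4-(2-ethoxyethoxy)-2-[3,4,5-tris(benzyloxy)phenyl]chroman-3-yl 3,4,5-tris(benzyloxy)benzoate | O=C(O[C@@H]1[C@@H](OCCOCC)c2c(OCc3ccccc3)cc(OCc3ccccc3)cc2O[C@@H]1c1cc(OCc2ccccc2)c(OCc2ccccc2)c(OCc2ccccc2)c1)c1cc(OCc2ccccc2)c(OCc2ccccc2)c(OCc2ccccc2)c1
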